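**Retrosynthetic overview**

1. Numbering: C1 is the isopropenyl-bearing CH; the 14-membered carbocycle runs C1, C2, enoate C3=C4 (CO2Me on C4), C5, ketone C6, C7, methyl-bearing ether carbon C8, C9, ketone C10, ether CH C11, C12, ketone C13, C14; an oxygen links C8 and C11 (oxolan-3-one ring).
2. Feature and key disconnection: C12–C13 lies between C11 (oxygen-bearing, α to the C10 ketone) and C14, so the C13 ketone is taken back to a ring alkyne C12≡C13 whose hydration those neighbours direct; the cycloalkyne is opened by ring-closing alkyne metathesis to a diyne with a propynyl group on C11 and a but-2-ynyl group on C1.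
3. The diyne is cut at the Z-enoate C3=C4 (Still–Gennari) into a γ-keto phosphonoacetate and (R)-3-isopropenylhept-5-ynal; C3, C2, C1, C14, C13 and the isopropenyl group of the latter are C3, C4, C5, C6, C1 and the isopropenyl group of (S)-carvone (epoxidation, Eschenmoser–Tanabe fragmentation).
4. The phosphonate goes back through a bromomethyl ketone to 2-deoxy-D-ribose: sugar C4 = C11, C3 = C10 (kept as OTBS until the ring is closed), C1 = C8 (MeLi, then allylation of the oxocarbenium ion cis to the C10 oxygen), C5 = C12 (Corey–Fuchs), allyl group = C7–C5.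
5. Ring order: the oxolane ring comes from the sugar and is present throughout; the 14-membered carbocycle is closed at step 15; oxidation at C10 and hydration at C13 finish the target.

Key step: step 15

Remark: the C10 carbonyl is carried as its TBS (tert-butyldimethylsilyl) protected alcohol through olefination and ring closure, because a 2-(alk-1-ynyl)oxolan-3-one is a β,γ-ynone that would lose the C11 configuration and drift to the allenone under basic conditions; it is oxidised to the ketone directly before the hydration.

**Route**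

Step 1
Reactants: 1 (S)-carvone
Product: 2 (1S,4S,6S)-1-methyl-4-(prop-1-en-2-yl)-7-oxabicyclo[4.1.0]heptan-2-one
Conditions: 30% aq H2O2, NaOH (cat.), MeOH, 0 °C
Reagents that add atoms: hydrogen peroxide, OO
Why: Weitz–Scheffer nucleophilic epoxidation attacks only the enone (the isopropenyl group is not electrophilic) and hydroperoxide adds anti to the isopropenyl group to give the trans epoxide, whose two new stereocentres are erased in step 2.

Step 2
Reactants: 2 carvone epoxide; 3 p-toluenesulfonyl hydrazide
Product: 5 (R)-3-(prop-1-en-2-yl)hept-5-ynal, via tosylhydrazone 4 (not isolated)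
Conditions: TsNHNH2 (1.0 equiv), CH2Cl2/AcOH 1:1, −20 °C to rt
Reagents that add atoms: none
Why: Eschenmoser–Tanabe fragmentation, in which the tosylhydrazone opens the epoxide to an alkoxy diazene that fragments with loss of N2 and sulfinate, turns carvone C1–C2 into the methyl-capped alkyne and C3 into the aldehyde while the isopropenyl-bearing stereocentre (later C1) is untouched.

Step 3
Reactants: 6 2-deoxy-D-ribose
Product: 7 2-deoxy-D-ribono-1,4-lactone [(4S,5R)-4-hydroxy-5-(hydroxymethyl)oxolan-2-one]
Conditions: Br2, H2O, rt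
Reagents that add atoms: none
Why: Bromine-water oxidation of the aldose hemiacetal should give the aldonolactone, which settles as the five-membered 1,4-lactone without touching either stereocentre.

Step 4
Reactants: 7 2-deoxy-D-ribono-1,4-lactone
Product: 8 (4S,5R)-4-(TBSO)-5-(TBSOCH2)oxolan-2-one
Conditions: TBSCl (2.5 equiv), imidazole, DMF, rt
Reagents that add atoms: tert-butyldimethylsilyl chloride, CC(C)(C)[Si](C)(C)Cl
Why: Imidazole-promoted silylation protects both hydroxyls for the organolithium step and leaves the primary ether as the more labile one for step 7.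

Step 5
Reactants: 8 bis-TBS lactone
Product: 9 (4S,5R)-4-(TBSO)-5-(TBSOCH2)-2-methyloxolan-2-ol (anomeric mixture)
Conditions: MeLi (1.1 equiv), THF, −78 °C; AcOH quench at −78 °C
Reagents that add atoms: methyllithium, [Li]C
Why: Addition of MeLi to the lactone stops at the lithium hemiketal alkoxide at −78 °C and outruns enolisation and β-elimination of the silyloxy group, so protonation should give the methyl ketose, whose anomeric configuration is of no consequence.

Step 6
Reactants: 9 methyl hemiketal
Product: 10 (2R,4S,5R)-2-allyl-4-(TBSO)-5-(TBSOCH2)-2-methyloxolane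
Conditions: allylSiMe3 (3 equiv), BF3·OEt2, CH2Cl2, −78 to −50 °C
Reagents that add atoms: allyltrimethylsilane, C=CC[Si](C)(C)C
Why: Hosomi–Sakurai C-glycosylation of the methyl-substituted oxocarbenium ion, in which the allylsilane attacks the envelope from its inside face with the C10 silyloxy group pseudoaxial, places the allyl group cis to the C10 oxygen and trans to the C11 side chain and so should set the quaternary centre C8 (1,3-cis rule for 3-alkoxy furanosyl cations, the face hydride takes in 2-deoxy-C-nucleoside reductions).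

Step 7
Reactants: 10 bis-silyl ether
Product: 11 [(2R,3S,5R)-3-(TBSO)-5-methyl-5-(prop-2-en-1-yl)oxolan-2-yl]methanol
Conditions: HF·pyridine, pyridine, THF, 0 °C
Reagents that add atoms: none
Why: Buffered HF·pyridine cleaves the unhindered primary TBS ether well before the secondary one on C10 (steric differentiation in silyl ether cleavage).

Step 8
Reactants: 11 primary alcohol
Product: 12 (2S,3S,5R)-3-(TBSO)-5-methyl-5-(prop-2-en-1-yl)oxolane-2-carbaldehyde
Conditions: Dess–Martin periodinane (DMP), CH2Cl2, 0 °C to rt; used crude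
Reagents that add atoms: none
Why: Dess–Martin oxidation under non-basic conditions should give the α-alkoxy aldehyde without epimerising C11.

Step 9
Reactants: 12 aldehyde
Product: 13 (2R,4S,5R)-2-allyl-4-(TBSO)-5-(2,2-dibromoethenyl)-2-methyloxolane
Conditions: CBr4, PPh3, Zn, CH2Cl2, 0 °C to rt
Reagents that add atoms: carbon tetrabromide, BrC(Br)(Br)Br
Why: Corey–Fuchs dibromo-olefination with the ylide made in the flask is neutral, so the C11 stereocentre next to the aldehyde and the silyl ether should survive.

Step 10
Reactants: 13 dibromoalkene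
Product: 15 (2R,4S,5R)-2-allyl-4-(TBSO)-2-methyl-5-(prop-1-yn-1-yl)oxolane, via lithium acetylide 14 (not isolated)
Conditions: n-BuLi (2.1 equiv), THF, −78 to 0 °C; then MeI, −78 °C to rt
Reagents that add atoms: iodomethane, CI
Why: Second stage of the Corey–Fuchs sequence, Br/Li exchange and rearrangement to the alkyne, deprotonation to the acetylide and C-methylation, gives the methyl-capped alkyne while silyl ether, allyl group and ring ether are inert to n-BuLi at low temperature.

Step 11
Reactants: 15 allyl propynyl oxolane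
Product: 16 1-bromo-3-[(2R,4S,5R)-4-(TBSO)-2-methyl-5-(prop-1-yn-1-yl)oxolan-2-yl]propan-2-ol (both carbinol epimers)
Conditions: NBS, DMSO/H2O, 0 °C
Reagents that add atoms: N-bromosuccinimide, O=C1CCC(=O)N1Br; water, O
Why: Bromohydrin formation (bromonium ion opened by water at the more substituted C6) is faster on the monosubstituted alkene than on the internal alkyne, and the two C6 epimers converge in step 12.

Step 12
Reactants: 16 bromohydrin
Product: 17 1-bromo-3-[(2S,4S,5R)-4-(TBSO)-2-methyl-5-(prop-1-yn-1-yl)oxolan-2-yl]propan-2-one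
Conditions: DMP, CH2Cl2, rt
Reagents that add atoms: none
Why: Dess–Martin oxidation should convert both carbinol epimers into the single α-bromo ketone under conditions that do not enolise it.

Step 13
Reactants: 17 bromomethyl ketone; 18 methyl bis(2,2,2-trifluoroethyl)phosphonoacetate
Product: 19 methyl 2-[bis(2,2,2-trifluoroethoxy)phosphoryl]-5-[(2S,4S,5R)-4-(TBSO)-2-methyl-5-(prop-1-yn-1-yl)oxolan-2-yl]-4-oxopentanoate (both C2 epimers)
Conditions: 18 (1.5 equiv), NaH, THF, 0 °C; then 17, 0 °C to rt
Reagents that add atoms: none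
Why: SN2 alkylation of the soft, weakly basic sodium phosphonoacetate at the primary α-bromo ketone carbon forms C4–C5, excess 18 limiting double alkylation, and the C4 epimers converge in step 14.

Step 14
Reactants: 19 γ-keto phosphonate; 5 (R)-3-(prop-1-en-2-yl)hept-5-ynal
Product: 20 methyl (2Z,5S)-2-{3-[(2S,4S,5R)-4-(TBSO)-2-methyl-5-(prop-1-yn-1-yl)oxolan-2-yl]-2-oxopropyl}-5-(prop-1-en-2-yl)non-2-en-7-ynoate
Conditions: KHMDS (1.0 equiv), 18-crown-6, THF, −78 °C; then 5
Reagents that add atoms: none
Why: Still–Gennari olefination, in which the electron-poor bis(trifluoroethyl) phosphonate with a dissociated potassium counter-ion eliminates from the kinetic adduct before it equilibrates, should place the aldehyde chain cis to the ester (Z), and because the phosphonate C–H is by far the most acidic site of 19 one equivalent of base leaves the ketones and C11–H alone.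

Step 15
Reactants: 20 diyne
Product: 21 TBS-protected cycloalkyne (target numbering: C12≡C13; C10–OTBS; 1S,3Z,8S,10S,11R)
Conditions: [Mo(≡C-C6H4-4-OMe)(OSiPh3)3] (10 mol %), MS 5 Å, toluene, 2 mM, rt to 60 °C
Reagents that add atoms: none
Why: The alkylidyne adds to one methyl-capped alkyne to give a metallacyclobutadiene ([2+2]) and cycloreverts, then does the same with the second alkyne of the same molecule, so that the two capping C–CH3 units leave as but-2-yne and C12≡C13 is formed; the closest known reaction type is ring-closing alkyne metathesis of bis(methyl-capped) diynes with molybdenum alkylidyne silanolate catalysts. The 14-membered carbocycle (13-membered along the ether bridge) closes by end-to-end macrocyclisation at the new triple bond, a ring large enough to hold an alkyne without strain. No stereocentre is formed, and C1, C8, C10 and C11 are spectators. The step needs chemoselectivity for the two alkynes, which the alkylidyne provides because it does not engage the isopropenyl group, the enoate, the ketone or the silyl ether and needs no base, so C11 and the β-alkoxy ketone are not at risk. It also needs closure over oligomerisation, which high dilution and trapping of but-2-yne in the 5 Å sieves should secure, with the Z-enoate and the 2,5-trans oxolane expected to act as turn elements in the chain.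

Step 16
Reactants: 21 TBS-protected cycloalkyne
Product: 22 cycloalkyne C10 alcohol (1S,3Z,8S,10S,11R)
Conditions: HF·pyridine, pyridine, THF, 0 °C to rt
Reagents that add atoms: none
Why: Fluoride cleavage of the secondary TBS ether under buffered, non-basic conditions should be tolerated by the β-alkoxy ketone, the enoate and the cycloalkyne.

Step 17
Reactants: 22 cycloalkyne C10 alcohol
Product: 23 cycloalkyne C10 ketone (β,γ-ynone; 1S,3Z,8R,11R)
Conditions: DMP, CH2Cl2, 0 °C; used at once
Reagents that add atoms: none
Why: Dess–Martin oxidation of the homopropargylic alcohol under neutral to weakly acidic conditions should give the β,γ-ynone without the base that would cause ynone-to-allenone isomerisation or C11 epimerisation.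

Step 18
Reactants: 23 cycloalkyne C10 ketone
Product: 24 target CNP0163183.3 (1S,3Z,8R,11R)
Conditions: NaAuCl4·2H2O (5 mol %), THF/H2O 10:1, rt
Reagents that add atoms: water, O
Why: Carbonyl-assisted gold-catalysed alkyne hydration, in which the C10 carbonyl oxygen attacks the activated alkyne at C13 (5-endo-dig), water opens the cyclic oxocarbenium ion at C10 and protodeauration releases the 1,4-diketone, should put the new carbonyl on C13 (the inductive pull of the C11 oxygen points the same way), and excess water should intercept the oxocarbenium ion before it loses the C11 proton to a furan.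

**Compound list**

1 | (S)-carvone | CC1=CC[C@H](C(C)=C)CC1=O | starting material
2 | (1S,4S,6S)-1-methyl-4-(prop-1-en-2-yl)-7-oxabicyclo[4.1.0]heptan-2-one | C[C@]12O[C@H]1C[C@H](C(C)=C)CC2=O | intermediate
3 | p-toluenesulfonyl hydrazide | Cc1ccc(cc1)S(=O)(=O)NN | starting material
4 | tosylhydrazone of 2 | C[C@]12O[C@H]1C[C@H](C(C)=C)CC2=NNS(=O)(=O)c1ccc(C)cc1 | intermediate
5 | (R)-3-(prop-1-en-2-yl)hept-5-ynal | O=CC[C@H](C(C)=C)CC#CC | intermediate
6 | 2-deoxy-D-ribose (open-chain form) | O=CC[C@H](O)[C@H](O)CO | starting material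
7 | 2-deoxy-D-ribono-1,4-lactone | O=C1C[C@H](O)[C@@H](CO)O1 | intermediate
8 | (4S,5R)-4-(TBSO)-5-(TBSOCH2)oxolan-2-one | O=C1C[C@H](O[Si](C)(C)C(C)(C)C)[C@@H](CO[Si](C)(C)C(C)(C)C)O1 | intermediate
9 | (4S,5R)-4-(TBSO)-5-(TBSOCH2)-2-methyloxolan-2-ol, anomeric mixture | CC1(O)C[C@H](O[Si](C)(C)C(C)(C)C)[C@@H](CO[Si](C)(C)C(C)(C)C)O1 | intermediate
10 | (2R,4S,5R)-2-allyl-4-(TBSO)-5-(TBSOCH2)-2-methyloxolane | C=CC[C@]1(C)C[C@H](O[Si](C)(C)C(C)(C)C)[C@@H](CO[Si](C)(C)C(C)(C)C)O1 | intermediate
11 | [(2R,3S,5R)-3-(TBSO)-5-methyl-5-(prop-2-en-1-yl)oxolan-2-yl]methanol | C=CC[C@]1(C)C[C@H](O[Si](C)(C)C(C)(C)C)[C@@H](CO)O1 | intermediate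
12 | (2S,3S,5R)-3-(TBSO)-5-methyl-5-(prop-2-en-1-yl)oxolane-2-carbaldehyde | C=CC[C@]1(C)C[C@H](O[Si](C)(C)C(C)(C)C)[C@@H](C=O)O1 | intermediate
13 | (2R,4S,5R)-2-allyl-4-(TBSO)-5-(2,2-dibromoethenyl)-2-methyloxolane | C=CC[C@]1(C)C[C@H](O[Si](C)(C)C(C)(C)C)[C@@H](C=C(Br)Br)O1 | intermediate
14 | lithium acetylide of the C11 ethynyl oxolane | C=CC[C@]1(C)C[C@H](O[Si](C)(C)C(C)(C)C)[C@@H](C#C[Li])O1 | intermediate
15 | (2R,4S,5R)-2-allyl-4-(TBSO)-2-methyl-5-(prop-1-yn-1-yl)oxolane | C=CC[C@]1(C)C[C@H](O[Si](C)(C)C(C)(C)C)[C@@H](C#CC)O1 | intermediate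
16 | 1-bromo-3-[(2R,4S,5R)-4-(TBSO)-2-methyl-5-(prop-1-yn-1-yl)oxolan-2-yl]propan-2-ol, both carbinol epimers | BrCC(O)C[C@]1(C)C[C@H](O[Si](C)(C)C(C)(C)C)[C@@H](C#CC)O1 | intermediate
17 | 1-bromo-3-[(2S,4S,5R)-4-(TBSO)-2-methyl-5-(prop-1-yn-1-yl)oxolan-2-yl]propan-2-one | BrCC(=O)C[C@]1(C)C[C@H](O[Si](C)(C)C(C)(C)C)[C@@H](C#CC)O1 | intermediate
18 | methyl bis(2,2,2-trifluoroethyl)phosphonoacetate | COC(=O)CP(=O)(OCC(F)(F)F)OCC(F)(F)F | starting material
19 | methyl 2-[bis(2,2,2-trifluoroethoxy)phosphoryl]-5-[(2S,4S,5R)-4-(TBSO)-2-methyl-5-(prop-1-yn-1-yl)oxolan-2-yl]-4-oxopentanoate, both C2 epimers | COC(=O)C(CC(=O)C[C@]1(C)C[C@H](O[Si](C)(C)C(C)(C)C)[C@@H](C#CC)O1)P(=O)(OCC(F)(F)F)OCC(F)(F)F | intermediate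
20 | diyne: methyl (2Z,5S)-2-{3-[(2S,4S,5R)-4-(TBSO)-2-methyl-5-(prop-1-yn-1-yl)oxolan-2-yl]-2-oxopropyl}-5-(prop-1-en-2-yl)non-2-en-7-ynoate | C=C(C)[C@H](CC#CC)C/C=C(\C(=O)OC)CC(=O)C[C@]1(C)C[C@H](O[Si](C)(C)C(C)(C)C)[C@@H](C#CC)O1 | intermediate
21 | TBS-protected cycloalkyne: 14-membered carbocycle, C12≡C13, C8–O–C11 oxolane bridge, C10–OTBS, C6 ketone, (3Z)-enoate with CO2Me on C4, isopropenyl on C1; (1S,8S,10S,11R) | C=C(C)[C@H]1C/C=C(\C(=O)OC)CC(=O)C[C@]2(C)C[C@H](O[Si](C)(C)C(C)(C)C)[C@@H](C#CC1)O2 | intermediate
22 | cycloalkyne C10 alcohol: as 21 with C10–OH; (1S,3Z,8S,10S,11R) | C=C(C)[C@H]1C/C=C(\C(=O)OC)CC(=O)C[C@]2(C)C[C@H](O)[C@@H](C#CC1)O2 | intermediate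
23 | cycloalkyne C10 ketone: as 21 with C10=O; (1S,3Z,8R,11R) | C=C(C)[C@H]1C/C=C(\C(=O)OC)CC(=O)C[C@]2(C)CC(=O)[C@@H](C#CC1)O2 | intermediate
24 | CNP0163183.3: ketones at C6, C10 and C13; (1S,3Z,8R,11R) | C=C(C)[C@H]1C/C=C(\C(=O)OC)CC(=O)C[C@]2(C)CC(=O)[C@@H](CC(=O)C1)O2 | target

**Step count**

Total: 18 steps. Longest linear sequence: 16 steps (steps 3 to 18, from 2-deoxy-D-ribose); the carvone branch (steps 1 and 2) joins at step 14.

**Steps most likely to fail**

1. Step 15 (ring-closing alkyne metathesis). What may go wrong: slow metallacycle formation at the branched propargylic ether end, so that acyclic diyne metathesis (oligomerisation) outruns closure, or loss of catalyst to the γ-keto enoate. Fallback: the C12≡C13 bond is made between fragments and the ring is closed at C3=C4 instead. It sets out from aldehyde 5 and phosphonate 19. Aldehyde 5 is converted (HC(OMe)3, PPTS, MeOH) into the dimethyl acetal F1. Alkyne cross-metathesis of 19 with an excess of F1 (same molybdenum catalyst, MS 5 Å, toluene, 0.1 M) should give the acetal phosphonate F2. Mild acetal hydrolysis (PPTS, wet acetone) should give the aldehyde phosphonate F3. Intramolecular Still–Gennari olefination of F3 under high dilution (KHMDS, 18-crown-6, THF, −78 °C, 1 mM) comes back to the route at cycloalkyne 21.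

2. Step 18 (hydration, together with the ynone of step 17). What may go wrong: cycloisomerisation of the β,γ-ynone to the fused furan in place of water capture, or enolisation toward C11 with loss of configuration or drift to the allenone. Fallback: the alkyne is hydrated before the C10 ketone exists. It sets out from cycloalkyne 21. Gold(I)-catalysed hydration ((Ph3P)AuNTf2, wet 1,4-dioxane, 50 °C), in which the oxygens on C11 and C10 deactivate C12 inductively so that water adds at C13, should give the C13 ketone silyl ether F4. HF·pyridine should then give the C10 alcohol F5. Dess–Martin oxidation of F5 comes back to the route at target 24.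

3. Step 14 (Still–Gennari olefination). What may go wrong: erosion of Z selectivity with the bulky, fully substituted phosphonate carbanion, retro-oxa-Michael opening at C8, or migration of the new double bond toward the C6 ketone under base. Fallback: the trisubstituted enoate is built by olefination with a small bromo phosphonate followed by cross-coupling. It sets out from 18, aldehyde 5 and bromoketone 17. Bromination of 18 (NaH, then NBS, THF, 0 °C) should give the bromophosphonoacetate F6. Its Horner–Wadsworth–Emmons reaction with 5 (t-BuOK, 18-crown-6, THF, −78 °C), which favours the (E)-α-bromoacrylate with the alkyl chain cis to the ester, should give the bromoacrylate F7. Zinc insertion into 17 (activated Zn, THF) should give the Reformatsky reagent F8. Palladium-catalysed Negishi-type coupling of F8 with F7 (Pd(dba)2, bulky phosphine, THF, rt), which retains the alkene geometry, comes back to the route at diyne 20.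

Further compounds
F1 | step 15 | (5R)-7,7-dimethoxy-5-(prop-1-en-2-yl)hept-2-yne | COC(OC)C[C@H](C(C)=C)CC#CC
F2 | step 15 | acetal phosphonate: 19 with the alkyne cap replaced by the (4R)-6,6-dimethoxy-4-(prop-1-en-2-yl)hex-1-yn-1-yl chain | COC(=O)C(CC(=O)C[C@]1(C)C[C@H](O[Si](C)(C)C(C)(C)C)[C@@H](C#CC[C@@H](C(C)=C)CC(OC)OC)O1)P(=O)(OCC(F)(F)F)OCC(F)(F)F
F3 | step 15 | aldehyde phosphonate: F2 with the acetal hydrolysed to the aldehyde | COC(=O)C(CC(=O)C[C@]1(C)C[C@H](O[Si](C)(C)C(C)(C)C)[C@@H](C#CC[C@@H](C(C)=C)CC=O)O1)P(=O)(OCC(F)(F)F)OCC(F)(F)F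
F4 | step 18 | C13 ketone silyl ether: target skeleton with C10–OTBS in place of the C10 ketone | C=C(C)[C@H]1C/C=C(\C(=O)OC)CC(=O)C[C@]2(C)C[C@H](O[Si](C)(C)C(C)(C)C)[C@@H](CC(=O)C1)O2
F5 | step 18 | C10 alcohol: target skeleton with C10–OH in place of the C10 ketone | C=C(C)[C@H]1C/C=C(\C(=O)OC)CC(=O)C[C@]2(C)C[C@H](O)[C@@H](CC(=O)C1)O2
F6 | step 14 | methyl 2-bromo-2-[bis(2,2,2-trifluoroethoxy)phosphoryl]acetate | COC(=O)C(Br)P(=O)(OCC(F)(F)F)OCC(F)(F)F
F7 | step 14 | methyl (2E,5S)-2-bromo-5-(prop-1-en-2-yl)non-2-en-7-ynoate | C=C(C)[C@H](CC#CC)C/C=C(/Br)C(=O)OC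
F8 | step 14 | bromozinc enolate (Reformatsky reagent) of 17 | C=C(O[Zn]Br)C[C@]1(C)C[C@H](O[Si](C)(C)C(C)(C)C)[C@@H](C#CC)O1
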